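## Structural features

The target is a 5-deoxy B-type proanthocyanidin dimer of the ent-fisetinidol-(4α→6)-catechin type. An upper flavan-3-ol (resorcinol-type ring A, pyran ring C, catechol ring B) is bonded through C4 to C6' of ring D of an intact (+)-catechin unit (rings D, F and E; lower-unit atoms are primed). Ring C carries three contiguous stereocentres, C2 (S), C3 (R) and C4 (S): ring B and the C3 hydroxyl are trans, the C3 hydroxyl and the ring D aryl group are cis. The lower unit keeps the remote pair C2' (R) and C3' (S) of natural catechin, so the upper unit belongs to the opposite enantiomeric series and cannot come from the same chiral pool. Seven phenols, four of them in two catechols, make the free compound sensitive to air and base; the doubly benzylic C4–C6' bond to a phloroglucinol-type ring is acid-labile, and C2 can epimerise by ring opening. The difficulty is twofold: the bond must go to C6' and not to the more accessible C8', and C4 must be 3,4-cis, whereas capture of a 2,3-trans flavan-4-yl cation by ring D gives mainly 3,4-trans. The feature used is that O1 sits on C8a, ortho to C4a. C4 with its ring D substituent can therefore be the exocyclic terminus of a ring A o-quinone methide whose carbonyl oxygen becomes O1, and C3 and C2 can be added as one two-carbon enolate unit that closes ring C and fixes C3 and C4 together.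

## Logic of the disconnections

21 ⇒ 20. The nine O–benzyl bonds and the C8'–Br bond are cut last. All phenols and both alcohols share one protecting group and the bromine that blocks C8' goes in the same operation, so 21 is exposed only once. The forward hydrogenolysis must not open the benzylic C2–O1 bonds or the C4–C6' bond.

20 ⇒ 19. The O1–C2 bond is cut. This removes ring C and the C2 stereocentre and leaves an acyclic carbinol next to the existing C3 and C4. The forward closure must deliver 2,3-trans; it goes through a ring B-stabilised benzylic cation, so the carbinol configuration of 19 is irrelevant.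

19 ⇒ 16 + 18 (from 17). The C2–ring B bond is cut. Ring B becomes a simple aryl nucleophile, made from commercial 17, and the rest an aldehyde masked as a lactol. The forward addition must be faster than enolisation at C3 and must tolerate the aryl bromide, which favours an arylmagnesium reagent.

16 ⇒ 15. No bond is cut; C2 is raised to the lactone oxidation level so that the next disconnection becomes possible. The forward reduction must stop at the lactol.

15 ⇒ 13 + 14 (from 11 and 12). The C3–C4 and O1–C2 bonds are cut together. This is the strategic cut: it removes ring C and both C3 and C4, and leaves a planar o-quinone methide and a two-carbon ketene. The forward step needs catalyst control of the enolate face, a cis (endo-type) approach, and C-alkylation ahead of O-acylation.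

13 ⇒ 11 ⇒ 10. The C4–S bond of 11 and, before it, the O–allyl bond of 10 are cut. A storable sulfone replaces a reactive methide, and the sulfone comes from a carbinol. The forward sequence must free the phenol and install the sulfone without letting the benzhydryl cation alkylate another arene.

10 ⇒ 9 (from 8) + 5. The C4–C4a bond is cut. The two halves become an aryllithium and an aldehyde of similar size, and the regiochemistry at ring D is fixed by the position of the formyl group. The forward addition must outrun bromine–lithium exchange at C8'.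

5 ⇒ 4 ⇒ 3 ⇒ 2 ⇒ 1. The C6'–CHO bond, the 3-O–benzyl bond, the C8'–Br bond and the four phenolic O–benzyl bonds are cut in turn. This leads back to the chiral pool, which supplies C2' and C3'. The forward steps rely on bromination going to C8' first, so that formylation can only go to C6'.

8 ⇒ 7 ⇒ 6, with 14 from 12 and 18 from 17. The O–allyl and O–benzyl bonds of the ring A piece are cut. The forward monobenzylation of 6 must favour the hydroxyl para to bromine; 12 and 17 are commercial.

## Other disconnections considered

Alternative 1: Ring D is cut at four bonds (C8'–C8a', C5'–C6', C7'–C8', C4a'–C5'). In the forward direction the ring F diazo ketone A2 is irradiated (Wolff rearrangement) in the presence of the flavan-4-yl siloxyalkyne A3; [2+2] addition, four-electron ring opening and six-electron closure give the phenol A1.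
- In its favour: the substitution pattern of ring D follows from the connectivity of the two partners. There is no C6'/C8' question and no bromine to install and remove, which is better than the chosen plan. The coupling is neutral and tolerates benzyl ethers.
- Against it: A3 must already carry all three ring C stereocentres, including the 3,4-cis C4, now with an alkynyl group. The central problem is moved, not solved, and the propargylic, benzylic C4–H is prone to epimerisation.
- Against it: A2 has to be made de novo with C2' and C3', so the two stereocentres that (+)-catechin supplies in the chosen plan must be created.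
- Against it: A1 carries an unneeded distinction between the C5' phenol and the C7' silyl ether and needs a separate desilylation.
- Comparison: convergence and the final global deprotection are equal to the chosen plan. In step economy it is clearly longer, since both partners need multistep stereoselective syntheses.

Alternative 2: O1–C2 and C2–C3 are cut. The 2-(1-arylvinyl)phenol A5 and 3,4-bis(benzyloxy)benzaldehyde A6 would condense under a chiral phosphoric acid (oxocarbenium formation, 6-endo attack of the alkene, loss of the C3 proton) to the 4-aryl flav-3-ene A4.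
- Correction: with the spatial arrangement of the target at C2, A4 is 2R by the sequence rules, not 2S, because ring B outranks the sp2 C3. It is labelled 2R here.
- In its favour: ring B enters as a cheap aldehyde in the ring-forming step, with no organometallic addition and no adjustment of oxidation level. On this point it is better than the chosen plan.
- Against it: C3 and C4 remain sp2 and are the harder pair to set. Syn addition by hydroboration would place the C4 hydrogen and the C3 oxygen cis, that is, ring D trans to the hydroxyl, the wrong C4 epimer. The 3,4-cis product needs a net anti addition: epoxidation, then hydride opening at a diaryl-stabilised C4, where ionisation, loss of stereochemical fidelity and rearrangement to a 3-ketone are likely.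
- Against it: A5 is a very electron-rich 1,1-diarylethene that Brønsted acid can protonate and dimerise.
- Comparison: the chosen plan sets C3 and C4 in the ring closure and leaves C2 to a conformationally biased cation closure; alternative 2 sets only C2 by catalyst. On paper the step count after the key step is equal (about four operations). A5 needs two or three steps more than 11 (oxidation of 10, methylenation, deallylation).

Alternative 3: O1–C2 and the C3–O bond are cut. Shi epoxidation of the (E)-alkene A8 gives the trans-epoxide A9; fluoride frees the ring A phenoxide, which opens the epoxide at benzylic C2 in a 6-endo mode with inversion to give A7.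
- In its favour: C2 and C3 come from a stereospecific sequence under reagent control. C2 is fixed by SN2 opening rather than by cation closure, which is better than the chosen plan on this point.
- In its favour: A8 could be reached from the same quinone methide 13 by catalytic asymmetric addition of an alkenylboron nucleophile. The count from 13 (addition, silylation, epoxidation, cyclisation, hydrogenolysis) is then equal to that of the chosen plan.
- Against it: C4 must first be set in an open chain without ring constraint. The dioxirane must then override the allylic diarylmethyl stereocentre, so a mismatched pairing is possible, and the less accessible antipode of the ketone catalyst may be needed.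
- Against it: A9 is a 3,4-dialkoxystyrene oxide and rearranges or solvolyses easily. 5-exo opening to a dihydrobenzofuran competes with the wanted 6-endo mode.
- Comparison: alternative 3 needs two independent reagent-controlled events (C4, then the epoxide face). The chosen plan needs one, in which the cis relation of C3 and C4 follows from the cyclic transition state.

Key step: step 9

Remarks before the steps.
- "Bromocatechinyl" in the names below means the (2R,3S)-3,5,7-tris(benzyloxy)-2-[3,4-bis(benzyloxy)phenyl]-8-bromochroman-6-yl group.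
- Assumption: the (5aS,10bR) antipode of the aminoindanol-derived N-mesityl triazolium chloride is taken to deliver the (3R,4S) lactone. If a model quinone methide shows the opposite sense, the (5aR,10bS) salt is used in the same way.
- The descriptors of the main-line structures were checked against the target: 15 is (3R,4S) and cis, 13 is E, and 20 and 21 are (2S,3R,4S) in the upper and (2R,3S) in the lower unit.

## Route

Step 1
Reactants: 1 (+)-catechin
Product: 2 5,7,3',4'-tetra-O-benzyl-(+)-catechin
Conditions: BnBr (4.4 equiv), K2CO3, DMF, 0 °C → rt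
Reagents that add atoms: benzyl bromide, BrCc1ccccc1
Why: Williamson etherification; K2CO3 deprotonates only the four phenols, so the secondary C3 hydroxyl stays free and C2/C3 are not touched.

Step 2
Reactants: 2 5,7,3',4'-tetra-O-benzyl-(+)-catechin
Product: 3 8-bromo-5,7,3',4'-tetra-O-benzyl-(+)-catechin
Conditions: NBS (1.0 equiv), CH2Cl2, −78 °C → rt
Reagents that add atoms: N-bromosuccinimide, O=C1CCC(=O)N1Br
Why: Electrophilic aromatic bromination; C8 is the more accessible position of the phloroglucinol-type ring and one equivalent of NBS at low temperature should stop at the monobromide, which blocks C8 for the rest of the route.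

Step 3
Reactants: 3 8-bromo-5,7,3',4'-tetra-O-benzyl-(+)-catechin
Product: 4 8-bromo-3,5,7,3',4'-penta-O-benzyl-(+)-catechin
Conditions: NaH, BnBr, n-Bu4NI (cat.), DMF, 0 °C → rt
Reagents that add atoms: benzyl bromide, BrCc1ccccc1
Why: Williamson etherification of the secondary alkoxide; it removes the last acidic proton before the formylation and the organolithium step.

Step 4
Reactants: 4 8-bromo-3,5,7,3',4'-penta-O-benzyl-(+)-catechin
Product: 5 8-bromo-6-formyl-3,5,7,3',4'-penta-O-benzyl-(+)-catechin
Conditions: POCl3, DMF, 0 → 70 °C; then aq. NaOAc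
Reagents that add atoms: N,N-dimethylformamide, CN(C)C=O; water, O
Why: Vilsmeier–Haack formylation; the chloroiminium ion attacks C6, the only free position of the trioxygenated ring and activated by two ortho and one para oxygen, while the catechol ring is far less nucleophilic.

Step 5
Reactants: 6 4-bromoresorcinol
Product: 7 5-(benzyloxy)-2-bromophenol
Conditions: BnBr (1.0 equiv), K2CO3 (1.0 equiv), acetone, rt
Reagents that add atoms: benzyl bromide, BrCc1ccccc1
Why: Williamson etherification with one equivalent of electrophile; the hydroxyl para to bromine is the less hindered and the ortho-bromo phenoxide the weaker nucleophile, so the wanted monoether should predominate and is separated from the dibenzyl ether and the regioisomer by chromatography.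

Step 6
Reactants: 7 5-(benzyloxy)-2-bromophenol
Product: 8 2-(allyloxy)-4-(benzyloxy)-1-bromobenzene
Conditions: allyl bromide, K2CO3, DMF, rt
Reagents that add atoms: allyl bromide, C=CCBr
Why: Williamson etherification; the allyl ether survives organolithium reagents at low temperature and is later removed under palladium catalysis, orthogonally to the benzyl ethers.

Step 7
Reactants: 8 2-(allyloxy)-4-(benzyloxy)-1-bromobenzene; 5 8-bromo-6-formyl-3,5,7,3',4'-penta-O-benzyl-(+)-catechin
Product: 10 [2-(allyloxy)-4-(benzyloxy)phenyl](bromocatechinyl)methanol (both carbinol epimers), via aryllithium 9 (not isolated)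
Conditions: 8 (1.2 equiv), n-BuLi, THF, −78 °C; then 5, −78 → −40 °C; aq. NH4Cl
Reagents that add atoms: none
Why: Bromine–lithium exchange gives an aryllithium stabilised by the ortho oxygen, which adds to the hindered aldehyde at −78 °C faster than it exchanges with the ring D bromide. The new carbinol centre forms as a mixture of epimers, which is of no consequence because this carbon becomes the sp2 methide carbon.

Step 8
Reactants: 10 [2-(allyloxy)-4-(benzyloxy)phenyl](bromocatechinyl)methanol
Product: 11 5-(benzyloxy)-2-[(bromocatechinyl)(p-tolylsulfonyl)methyl]phenol (both epimers at the sulfonyl carbon)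
Conditions: Pd(PPh3)4 (5 mol %), TolSO2H (4 equiv), CH2Cl2, rt
Reagents that add atoms: p-toluenesulfinic acid, Cc1ccc(cc1)S(=O)O
Why: Two known reactions run in one flask: Tsuji–Trost deallylation of the aryl allyl ether with sulfinate as allyl acceptor, and SN1 substitution of the doubly activated benzhydrol by the sulfinic acid through the ring D-stabilised cation, the sulfone being the thermodynamic product. The sulfone is the usual storable precursor from which base releases an o-quinone methide.

Step 9
Reactants: 11 5-(benzyloxy)-2-[(bromocatechinyl)(p-tolylsulfonyl)methyl]phenol; 12 benzyloxyacetyl chloride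
Product: 15 (3R,4S)-3,7-bis(benzyloxy)-4-(bromocatechinyl)chroman-2-one (cis-dihydrocoumarin), via o-quinone methide 13 (not isolated), via benzyloxyketene 14 (not isolated)
Conditions: 11, Cs2CO3 (3 equiv), toluene, rt, 30 min; then (5aS,10bR)-2-(2,4,6-trimethylphenyl)-5a,10b-dihydro-4H,6H-indeno[2,1-b][1,2,4]triazolo[4,3-d][1,4]oxazin-2-ium chloride (10 mol %), i-Pr2NEt (2 equiv), 12 (1.5 equiv, slow addition), 0 °C → rt
Reagents that add atoms: none
Why: Cs2CO3 eliminates p-toluenesulfinate from 11 (E1cB) to give the push–pull stabilised (E)-o-quinone methide 13 before any acylating agent is present, and i-Pr2NEt then dehydrochlorinates 12 to benzyloxyketene 14, which the free carbene intercepts as a (Z)-azolium enolate. The enolate carbon (future C3) adds to the methide carbon (future C4) of 13, and the ring A phenoxide so released acylates on the acyl azolium (future C2), giving the lactone and returning the carbene. The closest known reaction type is the N-heterocyclic carbene-catalysed formal [4+2] annulation of in situ o-quinone methides with azolium enolates from ketenes, acid chlorides or α-chloro aldehydes, which gives cis-3,4-disubstituted dihydrocoumarins; here it is applied to an α-benzyloxy enolate and a hindered methide. Ring C closes by intermolecular Michael addition (C3–C4) followed by 6-exo-trig lactonisation (O1–C2), formally an inverse-demand oxa-Diels–Alder reaction. C3 (R) is set by the enolate face that the indane wall of the catalyst leaves open, and C4 (S) by the compact endo-type arrangement of the E methide over that face, which places the benzyloxy group and the ring D aryl group cis. The step needs C-alkylation ahead of O-acylation (secured by forming 13 completely before the slow addition of 12), catalyst control over the remote C2'/C3' stereocentres (they lie several bonds from C4 and should exert little bias), and no epimerisation at C3 (favoured by the weak amine base and low temperature). The trioxygenated ring D and the 7-benzyloxy group lengthen the lifetime of 13 while its carbonyl keeps C4 electrophilic, and the blocked C8' leaves ring D without a nucleophilic position.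

Step 10
Reactants: 15 (3R,4S)-3,7-bis(benzyloxy)-4-(bromocatechinyl)chroman-2-one
Product: 16 (3R,4S)-3,7-bis(benzyloxy)-4-(bromocatechinyl)chroman-2-ol (lactol, both anomers)
Conditions: i-Bu2AlH (1.2 equiv), CH2Cl2, −78 °C; aq. potassium sodium tartrate
Reagents that add atoms: none
Why: Partial reduction of an aryl lactone; the tetrahedral aluminium hemiacetal is stable at −78 °C and gives the lactol on work-up, and C3 and C4 are not touched.

Step 11
Reactants: 16 (3R,4S)-3,7-bis(benzyloxy)-4-(bromocatechinyl)chroman-2-ol; 17 4-bromo-1,2-bis(benzyloxy)benzene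
Product: 19 (2R,3S)-2-(benzyloxy)-1-[3,4-bis(benzyloxy)phenyl]-3-[4-(benzyloxy)-2-hydroxyphenyl]-3-(bromocatechinyl)propan-1-ol (C1 epimers; mainly 1R expected), via arylmagnesium bromide 18 (not isolated)
Conditions: 17, Mg, I2 (cat.), THF, rt → 40 °C; then 16 (0.3 equiv relative to 18), 0 °C → rt; aq. NH4Cl
Reagents that add atoms: none
Why: Grignard addition to the open hydroxy-aldehyde form of the lactol, one equivalent of reagent being consumed by the hydroxyl; magnesium chelation between the aldehyde and the α-benzyloxy group should favour the 1,2-syn carbinol, but either epimer serves in step 12. An arylmagnesium reagent is chosen because it does not exchange with the ring D bromide.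

Step 12
Reactants: 19 (2R,3S)-2-(benzyloxy)-1-[3,4-bis(benzyloxy)phenyl]-3-[4-(benzyloxy)-2-hydroxyphenyl]-3-(bromocatechinyl)propan-1-ol
Product: 20 (2S,3R,4S)-3,7-bis(benzyloxy)-2-[3,4-bis(benzyloxy)phenyl]-4-(bromocatechinyl)chromane (nona-O-benzyl-8'-bromo derivative of the target)
Conditions: TsOH·H2O (10 mol %), CH2Cl2, 0 °C → rt
Reagents that add atoms: none
Why: Acid ionises the carbinol to a benzylic cation stabilised by the para benzyloxy group of ring B, which the ring A phenol captures in a six-membered ring closure (intramolecular SN1 etherification). C2 is set in this closure: the bulky ring D aryl group at C4 prefers the pseudo-axial position, which holds the cis C3 benzyloxy group equatorial, and ring B then takes the equatorial position trans to it, giving 2S. The blocked ring D and the unactivated C5 of ring A leave no competing carbon nucleophile.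

Step 13
Reactants: 20 (2S,3R,4S)-3,7-bis(benzyloxy)-2-[3,4-bis(benzyloxy)phenyl]-4-(bromocatechinyl)chromane
Product: 21 ent-fisetinidol-(4α→6)-catechin, (2S,3R,4S)-upper and (2R,3S)-lower unit (target)
Conditions: H2 (1 atm), Pd(OH)2/C, Et3N (1.5 equiv), THF/MeOH/H2O, rt
Reagents that add atoms: none
Why: Catalytic hydrogenolysis removes the nine benzyl ethers and reduces the aryl bromide in one operation; Et3N takes up the HBr so that the acid-labile C4–C6' bond and the benzylic C2–O1 bonds are not exposed to acid.

## Compound list

1 | (+)-catechin, (2R,3S) | O[C@H]1Cc2c(O)cc(O)cc2O[C@@H]1c1ccc(O)c(O)c1 | starting material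
2 | 5,7,3',4'-tetra-O-benzyl-(+)-catechin | O[C@H]1Cc2c(OCc3ccccc3)cc(OCc3ccccc3)cc2O[C@@H]1c1ccc(OCc2ccccc2)c(OCc2ccccc2)c1 | intermediate
3 | 8-bromo-5,7,3',4'-tetra-O-benzyl-(+)-catechin | O[C@H]1Cc2c(OCc3ccccc3)cc(OCc3ccccc3)c(Br)c2O[C@@H]1c1ccc(OCc2ccccc2)c(OCc2ccccc2)c1 | intermediate
4 | 8-bromo-3,5,7,3',4'-penta-O-benzyl-(+)-catechin | c1ccccc1CO[C@H]1Cc2c(OCc3ccccc3)cc(OCc3ccccc3)c(Br)c2O[C@@H]1c1ccc(OCc2ccccc2)c(OCc2ccccc2)c1 | intermediate
5 | 8-bromo-6-formyl-3,5,7,3',4'-penta-O-benzyl-(+)-catechin | c1ccccc1CO[C@H]1Cc2c(OCc3ccccc3)c(C=O)c(OCc3ccccc3)c(Br)c2O[C@@H]1c1ccc(OCc2ccccc2)c(OCc2ccccc2)c1 | intermediate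
6 | 4-bromoresorcinol | Oc1ccc(Br)c(O)c1 | starting material
7 | 5-(benzyloxy)-2-bromophenol | Oc1cc(OCc2ccccc2)ccc1Br | intermediate
8 | 2-(allyloxy)-4-(benzyloxy)-1-bromobenzene | C=CCOc1cc(OCc2ccccc2)ccc1Br | intermediate
9 | [2-(allyloxy)-4-(benzyloxy)phenyl]lithium | C=CCOc1cc(OCc2ccccc2)ccc1[Li] | intermediate
10 | [2-(allyloxy)-4-(benzyloxy)phenyl](bromocatechinyl)methanol, carbinol epimers | C=CCOc1cc(OCc2ccccc2)ccc1C(O)c1c(OCc3ccccc3)c(Br)c2c(c1OCc1ccccc1)C[C@H](OCc1ccccc1)[C@@H](c1ccc(OCc3ccccc3)c(OCc3ccccc3)c1)O2 | intermediate
11 | 5-(benzyloxy)-2-[(bromocatechinyl)(p-tolylsulfonyl)methyl]phenol, epimers at the sulfonyl carbon | Oc1cc(OCc2ccccc2)ccc1C(S(=O)(=O)c1ccc(C)cc1)c1c(OCc3ccccc3)c(Br)c2c(c1OCc1ccccc1)C[C@H](OCc1ccccc1)[C@@H](c1ccc(OCc3ccccc3)c(OCc3ccccc3)c1)O2 | intermediate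
12 | benzyloxyacetyl chloride | ClC(=O)COCc1ccccc1 | starting material
13 | (6E)-3-(benzyloxy)-6-[(bromocatechinyl)methylidene]cyclohexa-2,4-dien-1-one (ring A o-quinone methide) | c1(/C=C2/C(=O)C=C(OCc3ccccc3)C=C2)c(OCc3ccccc3)c(Br)c2c(c1OCc1ccccc1)C[C@H](OCc1ccccc1)[C@@H](c1ccc(OCc3ccccc3)c(OCc3ccccc3)c1)O2 | intermediate
14 | benzyloxyketene | O=C=COCc1ccccc1 | intermediate
15 | (3R,4S)-3,7-bis(benzyloxy)-4-(bromocatechinyl)chroman-2-one | c1ccccc1COc1ccc2c(c1)OC(=O)[C@H](OCc1ccccc1)[C@@H]2c1c(OCc3ccccc3)c(Br)c2c(c1OCc1ccccc1)C[C@H](OCc1ccccc1)[C@@H](c1ccc(OCc3ccccc3)c(OCc3ccccc3)c1)O2 | intermediate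
16 | (3R,4S)-3,7-bis(benzyloxy)-4-(bromocatechinyl)chroman-2-ol, anomers | c1ccccc1COc1ccc2c(c1)OC(O)[C@H](OCc1ccccc1)[C@@H]2c1c(OCc3ccccc3)c(Br)c2c(c1OCc1ccccc1)C[C@H](OCc1ccccc1)[C@@H](c1ccc(OCc3ccccc3)c(OCc3ccccc3)c1)O2 | intermediate
17 | 4-bromo-1,2-bis(benzyloxy)benzene | Brc1ccc(OCc2ccccc2)c(OCc2ccccc2)c1 | starting material
18 | [3,4-bis(benzyloxy)phenyl]magnesium bromide | Br[Mg]c1ccc(OCc2ccccc2)c(OCc2ccccc2)c1 | intermediate
19 | (2R,3S)-2-(benzyloxy)-1-[3,4-bis(benzyloxy)phenyl]-3-[4-(benzyloxy)-2-hydroxyphenyl]-3-(bromocatechinyl)propan-1-ol, C1 epimers | OC(c1ccc(OCc2ccccc2)c(OCc2ccccc2)c1)[C@H](OCc1ccccc1)[C@@H](c1ccc(OCc2ccccc2)cc1O)c1c(OCc3ccccc3)c(Br)c2c(c1OCc1ccccc1)C[C@H](OCc1ccccc1)[C@@H](c1ccc(OCc3ccccc3)c(OCc3ccccc3)c1)O2 | intermediate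
20 | (2S,3R,4S)-3,7-bis(benzyloxy)-2-[3,4-bis(benzyloxy)phenyl]-4-(bromocatechinyl)chromane | c1ccccc1COc1ccc2c(c1)O[C@@H](c1ccc(OCc3ccccc3)c(OCc3ccccc3)c1)[C@H](OCc1ccccc1)[C@@H]2c1c(OCc3ccccc3)c(Br)c2c(c1OCc1ccccc1)C[C@H](OCc1ccccc1)[C@@H](c1ccc(OCc3ccccc3)c(OCc3ccccc3)c1)O2 | intermediate
21 | ent-fisetinidol-(4α→6)-catechin, (2S,3R,4S)/(2'R,3'S) | Oc1ccc2c(c1)O[C@@H](c1ccc(O)c(O)c1)[C@H](O)[C@@H]2c1c(O)cc2c(c1O)C[C@H](O)[C@@H](c1ccc(O)c(O)c1)O2 | target

## Step count and least certain steps

Total: 13 steps. Longest linear sequence: 11 steps (steps 1–4 and 7–13, from 1).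

Step 9 (key step).
- Risk: carbon–carbon bond formation at the hindered, donor-stabilised methide may be slow. Ketene dimerisation or O-acylation of residual phenoxide then takes over. Weak facial control or base-induced epimerisation at C3 to the trans lactone is the second risk.
- Fallback: an auxiliary-controlled Michael addition–lactonisation. It sets out from 13, generated from 11 with Cs2CO3 as in step 9 and filtered. The sodium enolate (NaN(SiMe3)2, THF, −78 °C) of commercial (S)-4-benzyl-3-[(benzyloxy)acetyl]oxazolidin-2-one F1 adds to 13 to give the open-chain adduct F2. The usual sense of alkylation of such Z-enolates corresponds to 3R; a 3,4-trans isomer would be a separable diastereomer. On warming, the ring A phenoxide of F2 displaces the oxazolidinone and closes the lactone, and the route is rejoined at 15.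

Step 4.
- Risk: attack of the bulky chloroiminium ion at C6, flanked by two benzyloxy groups, may be sluggish. Forcing conditions invite ipso attack with loss or migration of bromine, or acid-promoted debenzylation.
- Fallback: a halogenation–metalation route with a smaller electrophile. It sets out from 4: iodination (NIS, catalytic CF3CO2H, MeCN/CH2Cl2) gives the 8-bromo-6-iodo compound F3. Selective iodine–magnesium exchange (i-PrMgCl·LiCl, THF, −40 °C; the dialkoxy-flanked bromide exchanges far more slowly) and quenching with DMF return the route at 5.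

Step 8.
- Risk: the long-lived benzhydryl cation may alkylate ring A of a second molecule (Friedel–Crafts oligomerisation). The very electron-rich sulfone may also ionise during isolation.
- Fallback: avoid the sulfone. It sets out from 10: neutral deallylation (Pd(PPh3)4, morpholine, THF) gives the free 2-hydroxybenzhydrol F4. F4 is dehydrated under catalytic diphenyl phosphate with 4 Å molecular sieves in toluene, the usual acid-catalysed entry to o-quinone methides from o-hydroxybenzhydrols. The acid is quenched by the Cs2CO3 of step 9, and the route is rejoined at 13.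

Step 11.
- Risk: in the basic medium the phenoxide–aldehyde may fragment by retro-Michael expulsion of the stabilised methide, or C3 may epimerise by enolisation before the aryl group adds.
- Fallback: a Weinreb amide route, which sets out from 15 and replaces steps 10 and 11. Opening with MeNH(OMe)·HCl/AlMe3 (CH2Cl2, 0 °C) gives the Weinreb amide F5. Excess 18 gives, after work-up, the aryl ketone F6; the carbonyl stays masked as the tetrahedral chelate while base is present. Reduction with NaBH4/CeCl3·7H2O in MeOH/THF rejoins the route at 19.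

Step 12.
- Risk: incomplete stereocontrol at C2 in the cation closure, or acid-induced heterolysis of the C4–ring D bond.
- Fallback: a stereospecific Mitsunobu etherification instead of the cation closure. It sets out from 19: the 1,2-syn (1R) epimer F7, expected as the major product of the chelation-controlled step 11, is separated. Treatment with PPh3 and DIAD (THF, 0 °C) closes the ring with inversion at the carbinol carbon, and the route is rejoined at 20.

## Further compounds

F1 | step 9 | (S)-4-benzyl-3-[(benzyloxy)acetyl]oxazolidin-2-one | O=C1OC[C@H](Cc2ccccc2)N1C(=O)COCc1ccccc1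
F2 | step 9 | (S)-4-benzyl-3-[(2R,3S)-2-(benzyloxy)-3-[4-(benzyloxy)-2-hydroxyphenyl]-3-(bromocatechinyl)propanoyl]oxazolidin-2-one | O=C1OC[C@H](Cc2ccccc2)N1C(=O)[C@H](OCc1ccccc1)[C@@H](c1ccc(OCc2ccccc2)cc1O)c1c(OCc3ccccc3)c(Br)c2c(c1OCc1ccccc1)C[C@H](OCc1ccccc1)[C@@H](c1ccc(OCc3ccccc3)c(OCc3ccccc3)c1)O2
F3 | step 4 | 8-bromo-6-iodo-3,5,7,3',4'-penta-O-benzyl-(+)-catechin | c1ccccc1CO[C@H]1Cc2c(OCc3ccccc3)c(I)c(OCc3ccccc3)c(Br)c2O[C@@H]1c1ccc(OCc2ccccc2)c(OCc2ccccc2)c1
F4 | step 8 | 5-(benzyloxy)-2-[(bromocatechinyl)(hydroxy)methyl]phenol, carbinol epimers | Oc1cc(OCc2ccccc2)ccc1C(O)c1c(OCc3ccccc3)c(Br)c2c(c1OCc1ccccc1)C[C@H](OCc1ccccc1)[C@@H](c1ccc(OCc3ccccc3)c(OCc3ccccc3)c1)O2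
F5 | step 11 | (2R,3S)-2-(benzyloxy)-3-[4-(benzyloxy)-2-hydroxyphenyl]-3-(bromocatechinyl)-N-methoxy-N-methylpropanamide | CON(C)C(=O)[C@H](OCc1ccccc1)[C@@H](c1ccc(OCc2ccccc2)cc1O)c1c(OCc3ccccc3)c(Br)c2c(c1OCc1ccccc1)C[C@H](OCc1ccccc1)[C@@H](c1ccc(OCc3ccccc3)c(OCc3ccccc3)c1)O2
F6 | step 11 | (2R,3S)-2-(benzyloxy)-1-[3,4-bis(benzyloxy)phenyl]-3-[4-(benzyloxy)-2-hydroxyphenyl]-3-(bromocatechinyl)propan-1-one | O=C(c1ccc(OCc2ccccc2)c(OCc2ccccc2)c1)[C@H](OCc1ccccc1)[C@@H](c1ccc(OCc2ccccc2)cc1O)c1c(OCc3ccccc3)c(Br)c2c(c1OCc1ccccc1)C[C@H](OCc1ccccc1)[C@@H](c1ccc(OCc3ccccc3)c(OCc3ccccc3)c1)O2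
F7 | step 12 | (1R,2R,3S)-epimer of 19 (1,2-syn carbinol) | O[C@H](c1ccc(OCc2ccccc2)c(OCc2ccccc2)c1)[C@H](OCc1ccccc1)[C@@H](c1ccc(OCc2ccccc2)cc1O)c1c(OCc3ccccc3)c(Br)c2c(c1OCc1ccccc1)C[C@H](OCc1ccccc1)[C@@H](c1ccc(OCc3ccccc3)c(OCc3ccccc3)c1)O2
A1 | alternative 1 | protected target with free C5' phenol and C7' triisopropylsilyl ether | c1ccccc1COc1ccc2c(c1)O[C@@H](c1ccc(OCc3ccccc3)c(OCc3ccccc3)c1)[C@H](OCc1ccccc1)[C@@H]2c1c(O[Si](C(C)C)(C(C)C)C(C)C)cc2c(c1O)C[C@H](OCc1ccccc1)[C@@H](c1ccc(OCc3ccccc3)c(OCc3ccccc3)c1)O2
A2 | alternative 1 | 2-diazo-1-[(2R,3S)-3-(benzyloxy)-2-[3,4-bis(benzyloxy)phenyl]-3,4-dihydro-2H-pyran-6-yl]ethan-1-one | [N-]=[N+]=CC(=O)C1=CC[C@H](OCc2ccccc2)[C@@H](c2ccc(OCc3ccccc3)c(OCc3ccccc3)c2)O1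
A3 | alternative 1 | 2,3-trans-3,4-cis 3,7-bis(benzyloxy)-2-[3,4-bis(benzyloxy)phenyl]-4-[(triisopropylsilyloxy)ethynyl]chromane | c1ccccc1COc1ccc2c(c1)O[C@@H](c1ccc(OCc3ccccc3)c(OCc3ccccc3)c1)[C@H](OCc1ccccc1)[C@@H]2C#CO[Si](C(C)C)(C(C)C)C(C)C
A4 | alternative 2 | (2R)-7-(benzyloxy)-2-[3,4-bis(benzyloxy)phenyl]-4-(bromocatechinyl)-2H-chromene | c1ccccc1COc1ccc2c(c1)O[C@@H](c1ccc(OCc3ccccc3)c(OCc3ccccc3)c1)C=C2c1c(OCc3ccccc3)c(Br)c2c(c1OCc1ccccc1)C[C@H](OCc1ccccc1)[C@@H](c1ccc(OCc3ccccc3)c(OCc3ccccc3)c1)O2
A5 | alternative 2 | 5-(benzyloxy)-2-[1-(bromocatechinyl)ethenyl]phenol | C=C(c1ccc(OCc2ccccc2)cc1O)c1c(OCc3ccccc3)c(Br)c2c(c1OCc1ccccc1)C[C@H](OCc1ccccc1)[C@@H](c1ccc(OCc3ccccc3)c(OCc3ccccc3)c1)O2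
A6 | alternative 2 | 3,4-bis(benzyloxy)benzaldehyde | O=Cc1ccc(OCc2ccccc2)c(OCc2ccccc2)c1
A7 | alternative 3 | protected target with free C3 hydroxyl | c1ccccc1COc1ccc2c(c1)O[C@@H](c1ccc(OCc3ccccc3)c(OCc3ccccc3)c1)[C@H](O)[C@@H]2c1c(OCc3ccccc3)c(Br)c2c(c1OCc1ccccc1)C[C@H](OCc1ccccc1)[C@@H](c1ccc(OCc3ccccc3)c(OCc3ccccc3)c1)O2
A8 | alternative 3 | (E)-1-[3,4-bis(benzyloxy)phenyl]-3-[4-(benzyloxy)-2-(tert-butyldimethylsilyloxy)phenyl]-3-(bromocatechinyl)prop-1-ene, (3S) | c1cc(OCc2ccccc2)c(OCc2ccccc2)cc1/C=C/[C@@H](c1ccc(OCc2ccccc2)cc1O[Si](C)(C)C(C)(C)C)c1c(OCc3ccccc3)c(Br)c2c(c1OCc1ccccc1)C[C@H](OCc1ccccc1)[C@@H](c1ccc(OCc3ccccc3)c(OCc3ccccc3)c1)O2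
A9 | alternative 3 | trans-epoxide of A8 | c1cc(OCc2ccccc2)c(OCc2ccccc2)cc1[C@H]4O[C@@H]4[C@@H](c1ccc(OCc2ccccc2)cc1O[Si](C)(C)C(C)(C)C)c1c(OCc3ccccc3)c(Br)c2c(c1OCc1ccccc1)C[C@H](OCc1ccccc1)[C@@H](c1ccc(OCc3ccccc3)c(OCc3ccccc3)c1)O2
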